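## Analysis of the target

The target 28 is a lignan γ-butyrolactone. Positions are numbered C1 (lactone carbonyl), C2, C3 and C4 (the OCH2 carbon); C2 carries the carbinol carbon C7 with a 4-hydroxy-3-methoxyphenyl ring, and C3 carries the benzylic carbon C7' of a 4-hydroxy-3-methoxybenzyl group. The three contiguous stereocentres are C7 (S), C2 (S) and C3 (R). The two ring substituents are trans, and the C7 hydroxyl is syn to the C2–C3 bond when C1–C2–C7–aryl is drawn as a zigzag. C2 lies between the lactone carbonyl and C7, so it can equilibrate and prefers trans, whereas C3 cannot be corrected in the target and has to be introduced in absolute form. The C2–C7 unit is an aldol, open to retro-aldol cleavage and dehydration under base, and the p-hydroxybenzylic alcohol ionises easily to a quinone methide, so the phenols stay masked to the end and the last steps must be nearly neutral. The difficulty is therefore the control of C7 next to an epimerisable centre and the mild end game, more than the carbon count. The strategy rests on the C1–C2–C7 unit: a lactone with an acyl carbon C7 on C2 is the Wolff product of a six-membered 3-diazo keto lactone in which C7 is the ring ketone and C3 is bonded to C7. Moving C3 from C7 to C2 contracts that ring to the γ-lactone and leaves C7 as an activated acyl group for the aryl ring.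

## Retrosynthetic reasoning

Target 28 is traced back to the bis-silyl ether 27 by cutting only the two O–Si bonds. Unmasking last means the p-hydroxybenzylic alcohol is never carried through another reaction.

Carbinol 27 is traced back to the aryl ketone 26 by the C7–H bond. The ketone and the lactone carbonyl form a 1,3-dicarbonyl unit that can hold a metal in a chelate, so hydride can be directed to the ketone face opposite C3. In 26 the C2 hydrogen is acidic, so C2 adopts the trans arrangement by itself; the reduction then has to fix only C7.

Ketone 26 is cut at the C7–aryl bond into thioester 20 and boronic acid 25. This places the second aryl ring on an acyl carbon that already sits on C2, and a base-free acyl cross-coupling suits the acidic C2–H. Boronic acid 25 goes back through aryl bromide 22 to bromophenol 21.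

Thioester 20 is the product of the key disconnection. Its C2–C3 bond is traced back to the C3–C7 bond of the diazo keto lactone 17, with thiophenol 18 as the trap for the intermediate acylketene 19. The cut is made here because the ring contraction delivers the lactone and the C7 acyl handle together, and because the migrating carbon C3 carries its configuration along unchanged. The forward reaction must make carbon, not the ring oxygen, migrate, and must not let C3 epimerise beforehand.

Diazo compound 17 comes from the pyrandione 16 by diazo transfer to its doubly activated methylene. Pyrandione 16 is opened at the lactone C–O bond to the hydroxy keto ester 15, and its protected form 14 is cut between the ketone carbon and the methylene into acid 10 and the malonate half-ester salt 11. This is a two-carbon chain extension that runs under near-neutral conditions, which matters because the stereocentre is α to the new ketone.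

Acid 10 is traced through imide 8 to imide 6 by cutting the bond between the stereocentre and the oxygen-bearing CH2 carbon (C3–C4). The forward reaction is an alkoxymethylation of the titanium enolate 7, in which auxiliary 4 decides the configuration of C3. The hydroxyl arrives masked as a benzyl ether so that it is inert during acid activation.

Imide 6 is assembled from acid 3 and auxiliary 4, and acid 3 is the silylated form of the commercial acid 1, which already contains C7', C3 and the future C7.

## Alternatives that were turned down

Alternative 1: The C2–C3 bond is cut symmetrically, so that both halves come from ferulic acid A2.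
- Forward key step: one-electron oxidation of A2 (anodic or chemical) gives two β-radicals that couple. Each carboxyl then adds to the quinone methide of the other half, giving the cis-fused bis-lactone A1.
- In favour: one operation from a cheap acid makes the C2–C3 bond, oxygenates C7 and fixes the relative configuration of three centres in a rigid bicycle. The remaining work is short: hydrogenolysis of one benzylic C–O bond to create the C7' methylene, reduction of the other lactone carbonyl to the C4 alcohol, and relactonisation.
- Against: A1 forms as a racemate with no element for asymmetric induction, so a single enantiomer requires a resolution that discards half the material. The two lactones of A1 are identical, so the hydrogenolysis that must cleave one benzylic C–O bond and spare the other is statistical at best. Phenol radical coupling also gives β–5 and β–O–4 dimers, and every later step runs with free phenols next to ionisable benzylic C–O bonds.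
- Comparison: A1 is clearly stronger in step economy and in the amount of structure one step creates. The chosen route offers instead an absolute configuration from an auxiliary, and two aryl arms that differ from the start because C7' comes from acid 1 and the C7 aryl from boronic acid 25.

Alternative 2: The C3–C4 bond is cut, and C4 is delivered as a silylmethyl radical tethered to the C7 oxygen.
- Forward key step: a tin hydride and an azo initiator convert the (bromomethyl)dimethylsilyl ether A4 into a silylmethyl radical. It adds 6-endo to C3 of the unsaturated ester, the C2 radical takes hydrogen, and the oxasilacyclohexane A3 results. Oxidative C–Si cleavage and lactonisation would follow.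
- In favour: the nucleophilic radical is polarity-matched to C3, the β-carbon of the acrylate, and the fully substituted C2 disfavours 5-exo closure. A single carbinol centre at C7 could in principle relay its configuration to C3 and C2 through the temporary ring.
- Against: C3 and C2 are both formed in the radical step. C3 depends on a flexible six-membered transition state, and C2 depends on hydrogen transfer to a planar ester radical. The C7'–H bonds of A4 are both allylic and benzylic and can quench the chain. A4 itself needs an enantioselective carbinol synthesis and control of alkene geometry. The oxidative C–Si cleavage has to tolerate two electron-rich arenes, and tin must be removed.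
- Comparison: the step count would be similar. The alternative is more convergent on paper, but the chosen route sets C3 by an auxiliary alkylation of predictable sense and derives C2 and C7 from it by equilibration and chelation, which is easier to defend than two radical-derived centres.

Alternative 3: The C1–C2 and C7–O bonds are cut.
- Forward key step: a silane with a trialkylborane initiator and a slow air feed converts the Se-phenyl selenocarbonate A6 into an alkoxycarbonyl radical. It closes 5-exo onto C2, and the benzylic C7 radical is captured by oxygen, giving the bis-silyl ether A5 of the target.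
- In favour: the lactone ring and the C7 oxygen are installed in one step under neutral conditions. The 5-exo closure should give the trans C2–C3 arrangement, and A6 has a single stereocentre, so this route would probably be three to four steps shorter than the chosen one.
- Against: C7 is created by capture of a freely rotating benzylic radical, so no element of A6 controls its configuration and both C7 epimers are expected. Hydrogen transfer from the silane competes with oxygen capture and would give the deoxy lactone, and balancing the chain against the air feed is delicate. Correcting C7 would need oxidation to the ketone and a selective reduction.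
- Comparison: the alternative wins on step economy up to the ring closure. After the C7 correction it would end with the same reduction as the chosen route, which reaches that ketone directly and without an epimer mixture.

Key step: step 8

Remarks on the chemistry:
- Both phenols are carried as triisopropylsilyl ethers, because aryl tert-butyldimethylsilyl ethers would be at risk under LiOH/H2O2 and para to the aryl ketone.
- C4 is introduced as a benzyloxymethyl group so that the hydroxyl is masked during acid activation.
- The malonate is used as its tert-butyl half-ester so that the six-membered lactone closes under acid, which the aryl silyl ether tolerates.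
- The boron partner is the free boronic acid, the form for which thioester–boronic acid coupling is established.
- Compounds 1, 4, 11, 18 and 21 are assumed to be purchased.
- Position labels C1–C4, C7 and C7' refer to the target; ring positions of the six-membered lactone are called "ring position n".

## Route

Step 1
Reactants: 1 3-(4-hydroxy-3-methoxyphenyl)propanoic acid
Product: 3 3-[3-methoxy-4-(triisopropylsilyloxy)phenyl]propanoic acid, via bis-silylated acid 2 (not isolated)
Conditions: i-Pr3SiCl (2.3 equiv), imidazole, DMF, rt; then AcOH/THF/H2O, rt
Reagents that add atoms: triisopropylsilyl chloride, CC(C)[Si](Cl)(C(C)C)C(C)C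
Why: Imidazole-promoted silylation covers both the phenol and the carboxyl; the silyl ester is much more labile to aqueous acid than the aryl silyl ether and should be hydrolysed selectively in the second stage.

Step 2
Reactants: 3 3-[3-methoxy-4-(triisopropylsilyloxy)phenyl]propanoic acid; 4 (R)-4-benzyloxazolidin-2-one
Product: 6 (R)-4-benzyl-3-{3-[3-methoxy-4-(triisopropylsilyloxy)phenyl]propanoyl}oxazolidin-2-one, via pivalic mixed anhydride 5 (not isolated)
Conditions: t-BuCOCl, Et3N, THF, −20 °C; then 4, LiCl, −20 °C → rt
Reagents that add atoms: none
Why: N-acylation of the Evans auxiliary through the mixed anhydride with LiCl/Et3N activation; the oxazolidinone attacks the less hindered carbonyl of 5, and no strong base touches the aryl silyl ether.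

Step 3
Reactants: 6 (R)-4-benzyl-3-{3-[3-methoxy-4-(triisopropylsilyloxy)phenyl]propanoyl}oxazolidin-2-one
Product: 8 (R)-4-benzyl-3-{(S)-2-[(benzyloxy)methyl]-3-[3-methoxy-4-(triisopropylsilyloxy)phenyl]propanoyl}oxazolidin-2-one, via chlorotitanium Z-enolate 7 (not isolated)
Conditions: TiCl4, i-Pr2NEt, CH2Cl2, 0 °C; then BnOCH2Cl, 0 °C
Reagents that add atoms: benzyl chloromethyl ether, ClCOCc1ccccc1
Why: Evans titanium-enolate alkylation: soft enolisation gives the chelated Z-enolate 7, the 4-benzyl group of the (R)-auxiliary shields one face, and the alkoxymethyl electrophile adds to the open face, which should set the new centre as S with high diastereoselectivity. The enolate is far more nucleophilic than the silyloxyanisole ring, so ring alkylation should not compete at 0 °C with a small excess of electrophile.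

Step 4
Reactants: 8 (R)-4-benzyl-3-{(S)-2-[(benzyloxy)methyl]-3-[3-methoxy-4-(triisopropylsilyloxy)phenyl]propanoyl}oxazolidin-2-one
Product: 10 (S)-2-[(benzyloxy)methyl]-3-[3-methoxy-4-(triisopropylsilyloxy)phenyl]propanoic acid, via peroxy acid 9 (not isolated)
Conditions: LiOH, H2O2, THF/H2O, 0 °C; then aq. Na2SO3; HCl to pH 3
Reagents that add atoms: hydrogen peroxide, OO
Why: Hydroperoxide cleavage of the Evans imide: the hydroperoxide anion attacks the exocyclic carbonyl, sulfite reduces peracid 9, and the α-centre should not epimerise at 0 °C. The aryl triisopropylsilyl ether should survive the short cold basic treatment, and auxiliary 4 is recovered.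

Step 5
Reactants: 10 (S)-2-[(benzyloxy)methyl]-3-[3-methoxy-4-(triisopropylsilyloxy)phenyl]propanoic acid; 11 potassium tert-butyl malonate
Product: 14 tert-butyl (S)-4-[(benzyloxy)methyl]-5-[3-methoxy-4-(triisopropylsilyloxy)phenyl]-3-oxopentanoate, via acyl imidazolide 12 (not isolated), via acylmalonate half-ester 13 (not isolated)
Conditions: CDI, THF, rt; then 11, MgCl2, Et3N, MeCN, rt → 40 °C; 1 M HCl work-up
Reagents that add atoms: none
Why: Masamune–Brooks homologation: imidazolide 12 C-acylates the magnesium malonate half-ester and 13 loses CO2 to give the β-keto ester. The medium is nearly neutral, so the stereocentre next to the new ketone should stay intact.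

Step 6
Reactants: 14 tert-butyl (S)-4-[(benzyloxy)methyl]-5-[3-methoxy-4-(triisopropylsilyloxy)phenyl]-3-oxopentanoate
Product: 16 (S)-5-[3-methoxy-4-(triisopropylsilyloxy)benzyl]dihydro-2H-pyran-2,4(3H)-dione, via hydroxy keto ester 15 (not isolated)
Conditions: H2 (1 atm), Pd/C, EtOAc, rt; filter, concentrate; then CF3CO2H, CH2Cl2, 0 °C → rt
Reagents that add atoms: none
Why: Hydrogenolysis frees the primary alcohol, and acid then cleaves the tert-butyl ester and closes the six-membered keto lactone (acid-mediated lactonisation of a δ-hydroxy β-keto tert-butyl ester, 6-exo-trig). The aryl silyl ether is stable to anhydrous acid, and 16 rests as the enol between ring positions 3 and 4, which keeps ring position 5 from enolising.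

Step 7
Reactants: 16 (S)-5-[3-methoxy-4-(triisopropylsilyloxy)benzyl]dihydro-2H-pyran-2,4(3H)-dione
Product: 17 (S)-3-diazo-5-[3-methoxy-4-(triisopropylsilyloxy)benzyl]dihydro-2H-pyran-2,4(3H)-dione
Conditions: 4-AcNHC6H4SO2N3, Et3N, MeCN, 0 °C
Reagents that add atoms: 4-acetamidobenzenesulfonyl azide, CC(=O)Nc1ccc(cc1)S(=O)(=O)N=[N+]=[N-]
Why: Regitz diazo transfer to the strongly acidic methylene at ring position 3 of the cyclic β-keto lactone needs only a tertiary amine at 0 °C. Before transfer the enolate protects ring position 5, and afterwards the ketone is a vinylogous diazo carbonyl of low α-acidity, so the stereocentre should hold.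

Step 8
Reactants: 17 (S)-3-diazo-5-[3-methoxy-4-(triisopropylsilyloxy)benzyl]dihydro-2H-pyran-2,4(3H)-dione; 18 thiophenol
Product: 20 S-phenyl (4R)-4-[3-methoxy-4-(triisopropylsilyloxy)benzyl]-2-oxotetrahydrofuran-3-carbothioate (epimers at ring position 3, trans expected to prevail), via acylketene 19 (not isolated)
Conditions: hν (λ ≥ 300 nm, Pyrex filter), 18 (3 equiv), degassed MeCN, 15 °C
Reagents that add atoms: none
Why: Excitation of the diazo dicarbonyl chromophore, held s-cis on both sides by the ring, expels N2 with a concerted 1,2-shift of ring position 5 (target C3) from the ketone carbon (target C7) to the diazo carbon (target C2), giving the ring-contracted acylketene 19; this is the photochemical Wolff rearrangement. The closest known reaction type is the Wolff ring contraction of cyclic 2-diazo-1,3-dicarbonyl compounds with nucleophilic capture of the ketene, for example 3-diazochroman-2,4-diones to 2-oxo-2,3-dihydrobenzofuran-3-carboxylic acid derivatives. The γ-lactone is thus closed by ring contraction through the new C2–C3 bond and not by an exo or endo cyclisation. Thiophenol adds across the strongly electrophilic acylketene to give the S-phenyl thioester. The migrating carbon keeps its configuration, as in all suprafacial 1,2-shifts, so the S centre of 17 becomes the R centre of 20 (same spatial arrangement, changed CIP ranking); the α-carbon of 20 arises on protonation, is acidic, should settle trans, and is not counted as set here. The step needs carbon and not ring-oxygen migration: the alkyl group on the ketone side migrates far more readily than the lactone oxygen, whose lone pair is engaged in ester resonance, so only the γ-lactone should form. Irradiation above 300 nm keeps the thiol outside the absorbing window, and the neutral medium avoids enolisation toward the stereocentre before nitrogen is lost.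

Step 9
Reactants: 21 4-bromo-2-methoxyphenol
Product: 22 (4-bromo-2-methoxyphenoxy)triisopropylsilane
Conditions: i-Pr3SiCl, imidazole, DMF, rt
Reagents that add atoms: triisopropylsilyl chloride, CC(C)[Si](Cl)(C(C)C)C(C)C
Why: Standard imidazole-promoted silylation of a phenol; the aryl bromide is inert.

Step 10
Reactants: 22 (4-bromo-2-methoxyphenoxy)triisopropylsilane
Product: 25 [3-methoxy-4-(triisopropylsilyloxy)phenyl]boronic acid, via aryllithium 23 (not isolated), via lithium aryltriisopropoxyborate 24 (not isolated)
Conditions: n-BuLi, THF, −78 °C; B(Oi-Pr)3, −78 °C → rt; 1 M HCl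
Reagents that add atoms: triisopropyl borate, CC(C)OB(OC(C)C)OC(C)C; water, O
Why: Bromine–lithium exchange, capture of aryllithium 23 as the ate complex 24 and acidic hydrolysis is the standard arylboronic acid synthesis; the bulky silyl ether should neither migrate nor cleave at −78 °C.

Step 11
Reactants: 20 S-phenyl (4R)-4-[3-methoxy-4-(triisopropylsilyloxy)benzyl]-2-oxotetrahydrofuran-3-carbothioate; 25 [3-methoxy-4-(triisopropylsilyloxy)phenyl]boronic acid
Product: 26 (4R)-3-[3-methoxy-4-(triisopropylsilyloxy)benzoyl]-4-[3-methoxy-4-(triisopropylsilyloxy)benzyl]dihydrofuran-2(3H)-one (ring position 3 epimerisable, trans expected)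
Conditions: Pd2(dba)3 (cat.), P(2-furyl)3, CuTC (monovalent copper thiophene-2-carboxylate, 1.5 equiv), THF, 50 °C
Reagents that add atoms: none
Why: Liebeskind–Srogl ketone synthesis: zerovalent palladium inserts into the acyl–sulfur bond, the thiophilic copper carboxylate takes up the thiolate and activates the boronic acid for transmetalation, and reductive elimination forms the C7–aryl bond. No base is added, which suits the acidic C2–H of this malonate-type thioester.

Step 12
Reactants: 26 (4R)-3-[3-methoxy-4-(triisopropylsilyloxy)benzoyl]-4-[3-methoxy-4-(triisopropylsilyloxy)benzyl]dihydrofuran-2(3H)-one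
Product: 27 (3S,4R)-3-{(S)-hydroxy[3-methoxy-4-(triisopropylsilyloxy)phenyl]methyl}-4-[3-methoxy-4-(triisopropylsilyloxy)benzyl]dihydrofuran-2(3H)-one
Conditions: Zn(BH4)2, Et2O, −20 → 0 °C; aq. NH4Cl
Reagents that add atoms: none
Why: Chelation-controlled (Cram-chelate) reduction of an α-substituted β-keto ester: zinc bridges the ketone and lactone carbonyls, and hydride adds to the ketone face on the side of the C2 hydrogen, away from C3, which should give the syn carbinol, here 7S. C2 stays trans to the C3 benzyl group because that arrangement is favoured in 26 and the neutral reagent does not enolise it.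

Step 13
Reactants: 27 (3S,4R)-3-{(S)-hydroxy[3-methoxy-4-(triisopropylsilyloxy)phenyl]methyl}-4-[3-methoxy-4-(triisopropylsilyloxy)benzyl]dihydrofuran-2(3H)-one
Product: 28 (3S,4R)-3-[(S)-hydroxy(4-hydroxy-3-methoxyphenyl)methyl]-4-(4-hydroxy-3-methoxybenzyl)dihydrofuran-2(3H)-one
Conditions: n-Bu4NF, AcOH (1:1), THF, 0 °C
Reagents that add atoms: none
Why: Aryl silyl ethers are cleaved quickly by fluoride because phenoxide is a good leaving group from silicon. Buffering with acetic acid keeps the medium near neutral, so that retro-aldol cleavage, C2 epimerisation and quinone methide formation should be suppressed.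

## Compound list

1 | 3-(4-hydroxy-3-methoxyphenyl)propanoic acid | COc1cc(CCC(=O)O)ccc1O | starting material
2 | triisopropylsilyl 3-[3-methoxy-4-(triisopropylsilyloxy)phenyl]propanoate | COc1cc(CCC(=O)O[Si](C(C)C)(C(C)C)C(C)C)ccc1O[Si](C(C)C)(C(C)C)C(C)C | intermediate
3 | 3-[3-methoxy-4-(triisopropylsilyloxy)phenyl]propanoic acid | COc1cc(CCC(=O)O)ccc1O[Si](C(C)C)(C(C)C)C(C)C | intermediate
4 | (R)-4-benzyloxazolidin-2-one | O=C1OC[C@@H](Cc2ccccc2)N1 | starting material
5 | 3-[3-methoxy-4-(triisopropylsilyloxy)phenyl]propanoic pivalic anhydride | COc1cc(CCC(=O)OC(=O)C(C)(C)C)ccc1O[Si](C(C)C)(C(C)C)C(C)C | intermediate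
6 | (R)-4-benzyl-3-{3-[3-methoxy-4-(triisopropylsilyloxy)phenyl]propanoyl}oxazolidin-2-one | COc1cc(CCC(=O)N2[C@H](Cc3ccccc3)COC2=O)ccc1O[Si](C(C)C)(C(C)C)C(C)C | intermediate
7 | trichlorotitanium (Z)-enolate of imide 6 | COc1cc(C/C=C(\O[Ti](Cl)(Cl)Cl)N2[C@H](Cc3ccccc3)COC2=O)ccc1O[Si](C(C)C)(C(C)C)C(C)C | intermediate
8 | (R)-4-benzyl-3-{(S)-2-[(benzyloxy)methyl]-3-[3-methoxy-4-(triisopropylsilyloxy)phenyl]propanoyl}oxazolidin-2-one | O=C(N1[C@H](Cc2ccccc2)COC1=O)[C@H](COCc1ccccc1)Cc1ccc(O[Si](C(C)C)(C(C)C)C(C)C)c(OC)c1 | intermediate
9 | (S)-2-[(benzyloxy)methyl]-3-[3-methoxy-4-(triisopropylsilyloxy)phenyl]propaneperoxoic acid | OOC(=O)[C@H](COCc1ccccc1)Cc1ccc(O[Si](C(C)C)(C(C)C)C(C)C)c(OC)c1 | intermediate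
10 | (S)-2-[(benzyloxy)methyl]-3-[3-methoxy-4-(triisopropylsilyloxy)phenyl]propanoic acid | OC(=O)[C@H](COCc1ccccc1)Cc1ccc(O[Si](C(C)C)(C(C)C)C(C)C)c(OC)c1 | intermediate
11 | potassium tert-butyl malonate | [K+].[O-]C(=O)CC(=O)OC(C)(C)C | starting material
12 | (S)-2-[(benzyloxy)methyl]-1-(imidazol-1-yl)-3-[3-methoxy-4-(triisopropylsilyloxy)phenyl]propan-1-one | O=C(n1ccnc1)[C@H](COCc1ccccc1)Cc1ccc(O[Si](C(C)C)(C(C)C)C(C)C)c(OC)c1 | intermediate
13 | (4S)-4-[(benzyloxy)methyl]-2-(tert-butoxycarbonyl)-5-[3-methoxy-4-(triisopropylsilyloxy)phenyl]-3-oxopentanoic acid (formed as its magnesium salt) | OC(=O)C(C(=O)OC(C)(C)C)C(=O)[C@H](COCc1ccccc1)Cc1ccc(O[Si](C(C)C)(C(C)C)C(C)C)c(OC)c1 | intermediate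
14 | tert-butyl (S)-4-[(benzyloxy)methyl]-5-[3-methoxy-4-(triisopropylsilyloxy)phenyl]-3-oxopentanoate | CC(C)(C)OC(=O)CC(=O)[C@H](COCc1ccccc1)Cc1ccc(O[Si](C(C)C)(C(C)C)C(C)C)c(OC)c1 | intermediate
15 | tert-butyl (S)-4-(hydroxymethyl)-5-[3-methoxy-4-(triisopropylsilyloxy)phenyl]-3-oxopentanoate | CC(C)(C)OC(=O)CC(=O)[C@H](CO)Cc1ccc(O[Si](C(C)C)(C(C)C)C(C)C)c(OC)c1 | intermediate
16 | (S)-5-[3-methoxy-4-(triisopropylsilyloxy)benzyl]dihydro-2H-pyran-2,4(3H)-dione | O=C1OC[C@H](Cc2ccc(O[Si](C(C)C)(C(C)C)C(C)C)c(OC)c2)C(=O)C1 | intermediate
17 | (S)-3-diazo-5-[3-methoxy-4-(triisopropylsilyloxy)benzyl]dihydro-2H-pyran-2,4(3H)-dione | O=C1OC[C@H](Cc2ccc(O[Si](C(C)C)(C(C)C)C(C)C)c(OC)c2)C(=O)C1=[N+]=[N-] | intermediate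
18 | thiophenol | Sc1ccccc1 | starting material
19 | (R)-4-[3-methoxy-4-(triisopropylsilyloxy)benzyl]-3-(oxomethylidene)dihydrofuran-2(3H)-one | O=C1OC[C@H](Cc2ccc(O[Si](C(C)C)(C(C)C)C(C)C)c(OC)c2)C1=C=O | intermediate
20 | S-phenyl (4R)-4-[3-methoxy-4-(triisopropylsilyloxy)benzyl]-2-oxotetrahydrofuran-3-carbothioate (ring position 3 epimerisable) | O=C1OC[C@H](Cc2ccc(O[Si](C(C)C)(C(C)C)C(C)C)c(OC)c2)C1C(=O)Sc1ccccc1 | intermediate
21 | 4-bromo-2-methoxyphenol | COc1cc(Br)ccc1O | starting material
22 | (4-bromo-2-methoxyphenoxy)triisopropylsilane | COc1cc(Br)ccc1O[Si](C(C)C)(C(C)C)C(C)C | intermediate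
23 | [3-methoxy-4-(triisopropylsilyloxy)phenyl]lithium | [Li]c1ccc(O[Si](C(C)C)(C(C)C)C(C)C)c(OC)c1 | intermediate
24 | lithium triisopropoxy[3-methoxy-4-(triisopropylsilyloxy)phenyl]borate | [Li+].CC(C)O[B-](OC(C)C)(OC(C)C)c1ccc(O[Si](C(C)C)(C(C)C)C(C)C)c(OC)c1 | intermediate
25 | [3-methoxy-4-(triisopropylsilyloxy)phenyl]boronic acid | OB(O)c1ccc(O[Si](C(C)C)(C(C)C)C(C)C)c(OC)c1 | intermediate
26 | (4R)-3-[3-methoxy-4-(triisopropylsilyloxy)benzoyl]-4-[3-methoxy-4-(triisopropylsilyloxy)benzyl]dihydrofuran-2(3H)-one (ring position 3 epimerisable) | O=C1OC[C@H](Cc2ccc(O[Si](C(C)C)(C(C)C)C(C)C)c(OC)c2)C1C(=O)c1ccc(O[Si](C(C)C)(C(C)C)C(C)C)c(OC)c1 | intermediate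
27 | (3S,4R)-3-{(S)-hydroxy[3-methoxy-4-(triisopropylsilyloxy)phenyl]methyl}-4-[3-methoxy-4-(triisopropylsilyloxy)benzyl]dihydrofuran-2(3H)-one | COc1cc(C[C@H]2COC(=O)[C@@H]2[C@H](O)c2ccc(O[Si](C(C)C)(C(C)C)C(C)C)c(OC)c2)ccc1O[Si](C(C)C)(C(C)C)C(C)C | intermediate
28 | (3S,4R)-3-[(S)-hydroxy(4-hydroxy-3-methoxyphenyl)methyl]-4-(4-hydroxy-3-methoxybenzyl)dihydrofuran-2(3H)-one | COc1cc(C[C@H]2COC(=O)[C@@H]2[C@H](O)c2ccc(O)c(OC)c2)ccc1O | target

## Step count and least certain steps

Total: 13 steps. Longest linear sequence: 11 steps (steps 1 to 8, then 11 to 13); steps 9 and 10 form the two-step side branch to 25.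

**Step 8 (key step).**
- What may go wrong: the photogenerated carbene may be intercepted by the thiol before it rearranges (S–H insertion, or reduction of the diazo group through thiyl radical chains). The acylketene 19 may dimerise before it is trapped. Part of the light may be lost to diazirine formation or to thiol photolysis.
- Fallback: ring contraction and thioester formation are separated. Diazo compound 17 is irradiated in aqueous THF so that water traps the ketene, which should give (4R)-4-[3-methoxy-4-(triisopropylsilyloxy)benzyl]-2-oxotetrahydrofuran-3-carboxylic acid F1. F1 is then coupled with thiophenol 18 using dicyclohexylcarbodiimide and catalytic 4-dimethylaminopyridine in CH2Cl2 at 0 °C, the usual way to malonic half-thioesters, and the route is rejoined at 20.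

**Step 11.**
- What may go wrong: the acidic C2–H allows a copper enolate or loss of thiolate to the acylketene, which diverts the thioester from oxidative addition. The electron-rich boronic acid may protodeboronate faster than it transmetalates.
- Fallback: the C7–aryl bond is made by enolate chemistry instead. Thioester 20 is heated in wet DMSO at 120 °C, where hydrolysis and decarboxylation should give (R)-4-[3-methoxy-4-(triisopropylsilyloxy)benzyl]dihydrofuran-2(3H)-one F2. Aryllithium 23 is quenched with DMF to give 3-methoxy-4-(triisopropylsilyloxy)benzaldehyde F3. The lithium enolate of F2 (LiN(SiMe3)2, THF, −78 °C) is added to F3, which should give the trans aldols as a mixture of 27 and its C7 epimer (3S,4R)-3-{(R)-hydroxy[3-methoxy-4-(triisopropylsilyloxy)phenyl]methyl}-4-[3-methoxy-4-(triisopropylsilyloxy)benzyl]dihydrofuran-2(3H)-one F4. Oxidation of the mixture with Dess–Martin periodinane rejoins the route at 26. The price is that the carbon delivered as C7 by the rearrangement is given up and brought back with the aldehyde.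

**Step 12.**
- What may go wrong: poor facial selectivity at C7 if the zinc chelate is incomplete (the ether solvent or the aryl oxygens compete for zinc), or if the electron-rich ketone reacts so slowly that unchelated reduction competes.
- Fallback: substrate control is replaced by catalyst control. Ketone 26 is reduced by Noyori transfer hydrogenation with RuCl(p-cymene)[(S,S)-TsDPEN] in HCO2H/Et3N; this catalyst configuration is the one that gives the S carbinol from aryl alkyl ketones when the aryl group outranks the alkyl group, as here, and the product is again 27. No new compound is involved.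

**Step 6.**
- What may go wrong: dehydration of the β-hydroxy ketone 15 to the α-methylene ketone, acid-catalysed enolisation toward the stereocentre with partial loss of configuration, decarboxylation of the β-keto acid before ring closure, or tert-butylation of the electron-rich ring.
- Fallback: the lactone is closed thermally through an acylketene, replacing steps 5 and 6. Acid 10 is condensed with Meldrum's acid (EDC·HCl, 4-dimethylaminopyridine, CH2Cl2) to give 5-{(S)-2-[(benzyloxy)methyl]-3-[3-methoxy-4-(triisopropylsilyloxy)phenyl]propanoyl}-2,2-dimethyl-1,3-dioxane-4,6-dione F5. Hydrogenolysis (H2, Pd/C, EtOAc) gives 5-{(S)-2-(hydroxymethyl)-3-[3-methoxy-4-(triisopropylsilyloxy)phenyl]propanoyl}-2,2-dimethyl-1,3-dioxane-4,6-dione F6. Heating F6 in toluene at 90 °C generates the acylketene, which the free hydroxyl captures, and the route is rejoined at 16 without acid or base.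

**Step 13.**
- What may go wrong: once the phenoxide para to the carbinol forms, retro-aldol cleavage or loss of configuration at C7 through a quinone methide can set in, and the aldol can epimerise at C2.
- Fallback: the order of the last two steps is inverted. Ketone 26 is desilylated first (n-Bu4NF/AcOH, THF, 0 °C), where no carbinol is present, to give (4R)-3-(4-hydroxy-3-methoxybenzoyl)-4-(4-hydroxy-3-methoxybenzyl)dihydrofuran-2(3H)-one F7. F7 is then reduced with excess Zn(BH4)2, which is expected to be slower because of the zinc phenoxide, and the route is rejoined at 28.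

## Further compounds

F1 | step 8 | (4R)-4-[3-methoxy-4-(triisopropylsilyloxy)benzyl]-2-oxotetrahydrofuran-3-carboxylic acid | O=C1OC[C@H](Cc2ccc(O[Si](C(C)C)(C(C)C)C(C)C)c(OC)c2)C1C(=O)O
F2 | step 11 | (R)-4-[3-methoxy-4-(triisopropylsilyloxy)benzyl]dihydrofuran-2(3H)-one | O=C1OC[C@H](Cc2ccc(O[Si](C(C)C)(C(C)C)C(C)C)c(OC)c2)C1
F3 | step 11 | 3-methoxy-4-(triisopropylsilyloxy)benzaldehyde | COc1cc(C=O)ccc1O[Si](C(C)C)(C(C)C)C(C)C
F4 | step 11 | (3S,4R)-3-{(R)-hydroxy[3-methoxy-4-(triisopropylsilyloxy)phenyl]methyl}-4-[3-methoxy-4-(triisopropylsilyloxy)benzyl]dihydrofuran-2(3H)-one | COc1cc(C[C@H]2COC(=O)[C@@H]2[C@@H](O)c2ccc(O[Si](C(C)C)(C(C)C)C(C)C)c(OC)c2)ccc1O[Si](C(C)C)(C(C)C)C(C)C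
F0 | step 12 | none | none
F5 | step 6 | 5-{(S)-2-[(benzyloxy)methyl]-3-[3-methoxy-4-(triisopropylsilyloxy)phenyl]propanoyl}-2,2-dimethyl-1,3-dioxane-4,6-dione | CC1(C)OC(=O)C(C(=O)[C@H](COCc2ccccc2)Cc2ccc(O[Si](C(C)C)(C(C)C)C(C)C)c(OC)c2)C(=O)O1
F6 | step 6 | 5-{(S)-2-(hydroxymethyl)-3-[3-methoxy-4-(triisopropylsilyloxy)phenyl]propanoyl}-2,2-dimethyl-1,3-dioxane-4,6-dione | CC1(C)OC(=O)C(C(=O)[C@H](CO)Cc2ccc(O[Si](C(C)C)(C(C)C)C(C)C)c(OC)c2)C(=O)O1
F7 | step 13 | (4R)-3-(4-hydroxy-3-methoxybenzoyl)-4-(4-hydroxy-3-methoxybenzyl)dihydrofuran-2(3H)-one | O=C1OC[C@H](Cc2ccc(O)c(OC)c2)C1C(=O)c1ccc(O)c(OC)c1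
A1 | alternative 1 | exo,exo-4,8-bis(4-hydroxy-3-methoxyphenyl)-3,7-dioxabicyclo[3.3.0]octane-2,6-dione | O=C1O[C@H](c2ccc(O)c(OC)c2)[C@H]3C(=O)O[C@H](c2ccc(O)c(OC)c2)[C@@H]13
A2 | alternative 1 | ferulic acid, (E)-3-(4-hydroxy-3-methoxyphenyl)prop-2-enoic acid | COc1cc(/C=C/C(=O)O)ccc1O
A3 | alternative 2 | methyl 6-aryl-4-(arylmethyl)-2,2-dimethyl-1-oxa-2-silacyclohexane-5-carboxylate (aryl = 4-tert-butyldimethylsilyloxy-3-methoxyphenyl) | C[Si]1(C)O[C@H](c2ccc(O[Si](C)(C)C(C)(C)C)c(OC)c2)[C@@H](C(=O)OC)[C@@H](Cc2ccc(O[Si](C)(C)C(C)(C)C)c(OC)c2)C1
A4 | alternative 2 | methyl 2-{(R)-aryl[(bromomethyl)dimethylsilyloxy]methyl}-4-arylbut-2-enoate (aryl = 4-tert-butyldimethylsilyloxy-3-methoxyphenyl, alkene geometry open) | COC(=O)C(=CCc1ccc(O[Si](C)(C)C(C)(C)C)c(OC)c1)[C@H](O[Si](C)(C)CBr)c1ccc(O[Si](C)(C)C(C)(C)C)c(OC)c1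
A5 | alternative 3 | bis(O-tert-butyldimethylsilyl) ether of the target at the two phenols | COc1cc(C[C@H]2COC(=O)[C@@H]2[C@H](O)c2ccc(O[Si](C)(C)C(C)(C)C)c(OC)c2)ccc1O[Si](C)(C)C(C)(C)C
A6 | alternative 3 | O-[(2R,3E)-2-(arylmethyl)-4-arylbut-3-en-1-yl] Se-phenyl carbonoselenoate (aryl = 4-tert-butyldimethylsilyloxy-3-methoxyphenyl) | O=C([Se]c1ccccc1)OC[C@H](Cc1ccc(O[Si](C)(C)C(C)(C)C)c(OC)c1)/C=C/c1ccc(O[Si](C)(C)C(C)(C)C)c(OC)c1
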